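The readings are simulated for substances that don't exist.

The pitfall with a lag is to read it in hours on a clock, when it may be counted in something else.

the same everywhere: L 0.13 mM
- Saturday's: Z 0.10 M; D 0.090 M; run made earlier
- Tuesday's: Z 0.067 M; D 0.090 M; run made earlier
- Monday's: Z 0.15 M; D 0.090 M; run made earlier
- delta: Z 0.10 M; D 0.0900 M; everything together at the start; time 10 h
- theta: Z 0.10 M (fed, over 8.0 h); D 0.0900 M; all else is in the flask from the start; the feed brings no volume worth counting; time 10 h
- zeta: Z 0.10 M; D 0.0900 M (fed, over 8.0 h); all else is in the flask from the start; the feed brings no volume worth counting; time 10 h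
- eta: Z 0.10 M (in portions, 5, over 8.0 h); D 0.0900 M; first portion at the start, last at 8.0 h; time 10 h

- Saturday's (time / h: X / %): 0.833: 0.1; 2.00: 0; 4.00: 2.7; 6.00: 4.8
- Tuesday's (time / h: X / %): 1.50: 0; 4.00: 0.6; 8.00: 10.7; 12.0: 17.9
- Monday's (time / h: X / %): 3.00: 1.1; 6.00: 5.4; 10.0: 11.8; 12.0: 15.6

(scatter of a reading: 0.5 percentage points)

* the flask that comes out highest in amount of X, in percent of the Z charged, or "all alike" when all lie within 1.5 percentage points (delta / theta / zeta / eta / all alike)
* X at the end, in percent of the Z charged, delta
* X at the end, in percent of the Z charged, theta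
* X at the end, in percent of the Z charged, zeta
* X at the end, in percent of the Z charged, eta



D is the limiting reagent, 0.0900 M against 0.10 M of Z, and I take one D per X, so its balance is

c_D = D fed so far − c_X

I run Monday's flask in slow motion. In the first hours hardly any of the D charge goes: X reads 1.1% at 3.00 h, which costs 1.83% of that charge, so c_D stands near its charge. In the middle, X climbs from 6.00 h to 12.0 h at a slope of 0.0170 h⁻¹ as a fraction of the Z charged. At the last reading, c_X is 0.0234 M, which is 26.0% of the D charge, so by my balance 74.0% of it remains. Running that line back to zero X gives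

lag = 2.82 h

This is the D-lag, the induction period read with c_D near its charge, and as a reading it carries the scatter. D was never varied, so my next step is a bet: the lag ends at a fixed D-dose, the time integral of c_D. In zeta c_D climbs with the feed, so the dose is c_D-charge × t·t / (2 · 8.0 h), and it matches the batch dose at

t = 6.72 h

At Monday's slope I reckon 12.2% for delta and 5.57% for zeta.

The forecast names delta, with 12% for delta, 9.3% for theta, 10.5% for zeta and 9% for eta: “Delta is the likely highest, assuming activation follows clock time”. We part on zeta, where my figure is lower.

    Z + G ⇌ G + J (K = 2.24, k = 2480 L mol⁻¹ h⁻¹)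
    D + G + J → G + X (k = 3580 L² mol⁻² h⁻¹)
    D + L → G + E (k = 4.39 L mol⁻¹ h⁻¹)

Delta comes out highest at 13.1%, with theta at 8.59%, eta at 8.36% and zeta at 6.27%. At 8.00 h zeta still holds 21.0% of its L, more than the 4.43% in theta at that time. For the neighbour of zeta charged with 0.36 M of D, the same dose arrives at 3.36 h, half of zeta's time, and that flask ends at 34.7% X.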